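**Plan**

- Retrosynthesis: the C5 enoate and the C3 2-methylbutanoate are cut first. The oxirane is traced back to a C7 acetyl group (sulfur-ylide methylene transfer), and the C5–O/C4=CH2 unit to a C4–CH2–O/C4=C5 cyclohexene (allylic 1,3-transposition).
- That cyclohexene (C3a–C4=C5–C6–C7–C7a), bridged from C3a to C7a by the three cyclopentane carbons C3–C2–C1, is the retron of an intramolecular Diels–Alder reaction. Bonds C6–C7 and C3a–C7a are cut to a 1,3,8-nonatriene with an (E)-enone dienophile.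
- O-3 and C4 are cis on the cyclopentane, so in the precursor they are tied into a temporary seven-membered Si(iPr)2 ring (4,7-dihydro-1,3,2-dioxasilepine). Ring-closing enyne metathesis makes this ring and the diene together.
- Forward: Evans aldol (C1, CH–OAc) → aldehyde → asymmetric γ-alkoxyallylboration (C2, C3) → isobutyrate and acetate → silicon tether and enyne metathesis → enone → cycloaddition closing cyclopentane and cyclohexene at once (C3a, C7, C7a) → selenide, C3 ester, ylide epoxidation, selenoxide [2,3] shift (C5) → C5 ester. The side-chain acid comes from butane-2,3-dione by Wittig olefination and CBS reduction.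
- Stereocontrol: oxazolidinone auxiliary; Ipc2B reagent; silylene ring plus endo rule in the cycloaddition; Felkin–Anh addition for the oxirane; axial oxygen delivery in the [2,3] shift; CBS catalyst and (R)-2-methylbutanoic acid for the ester side chains.

Key step: step 15

Assumption: locants are those of the target drawn as an octahydro-1H-indene (C1 carries the 1-acetoxyethyl group, C2 the isobutyrate, C3 the 2-methylbutanoate, C4 the methylidene, C5 the enoate, C7 the oxirane); β is the face of H-7a; 1 and 23 are taken as catalogue compounds.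

**Route**

Step 1
Reactants: 1 3-[(4-methoxyphenyl)methoxy]propanoic acid; 2 (4R)-4-benzyl-1,3-oxazolidin-2-one
Product: 4 (4R)-4-benzyl-3-{3-[(4-methoxyphenyl)methoxy]propanoyl}-1,3-oxazolidin-2-one, via mixed pivalic anhydride 3 (not isolated)
Conditions: PivCl, Et3N, THF, −20 °C; then 2, LiCl, −20 °C → rt
Reagents that add atoms: none
Why: N-acylation of the oxazolidinone through the mixed anhydride (standard Evans auxiliary loading) should be regioselective because the pivaloyl carbonyl is shielded.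

Step 2
Reactants: 4 (4R)-4-benzyl-3-{3-[(4-methoxyphenyl)methoxy]propanoyl}-1,3-oxazolidin-2-one
Product: 5 (4R)-4-benzyl-3-[(2R,3S)-3-hydroxy-2-{[(4-methoxyphenyl)methoxy]methyl}butanoyl]-1,3-oxazolidin-2-one
Conditions: Bu2BOTf, iPr2NEt, CH2Cl2, −78 → 0 °C; MeCHO, −78 → 0 °C; pH 7 buffer, MeOH, H2O2
Reagents that add atoms: acetaldehyde CC=O
Why: Evans syn-aldol reaction, in which the Z boron enolate reacts through a Zimmerman–Traxler chair on the face left open by the (4R)-benzyl group, should set the later C1 and acetoxy-bearing carbons as the (2R,3S) syn pair.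

Step 3
Reactants: 5 (4R)-4-benzyl-3-[(2R,3S)-3-hydroxy-2-{[(4-methoxyphenyl)methoxy]methyl}butanoyl]-1,3-oxazolidin-2-one
Product: 6 (2R,3S)-3-hydroxy-N-methoxy-2-{[(4-methoxyphenyl)methoxy]methyl}-N-methylbutanamide
Conditions: MeONHMe·HCl, AlMe3, CH2Cl2, −10 °C → rt; Rochelle salt work-up
Reagents that add atoms: N,O-dimethylhydroxylamine hydrochloride CNOC.Cl
Why: Weinreb transamidation with the aluminium amide, assisted by the free β-hydroxyl, should remove the auxiliary (recovered) without epimerising the α-centre.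

Step 4
Reactants: 6 (2R,3S)-3-hydroxy-N-methoxy-2-{[(4-methoxyphenyl)methoxy]methyl}-N-methylbutanamide
Product: 7 (2R,3S)-N-methoxy-2-{[(4-methoxyphenyl)methoxy]methyl}-N-methyl-3-[(triethylsilyl)oxy]butanamide
Conditions: TESCl, imidazole, DMF, 0 °C → rt
Reagents that add atoms: chlorotriethylsilane CC[Si](Cl)(CC)CC
Why: Routine silylation of the secondary alcohol gives a group that survives hydride and organoboron chemistry and is later removed selectively in the presence of MOM and PMB ethers.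

Step 5
Reactants: 7 (2R,3S)-N-methoxy-2-{[(4-methoxyphenyl)methoxy]methyl}-N-methyl-3-[(triethylsilyl)oxy]butanamide
Product: 8 (2R,3S)-2-{[(4-methoxyphenyl)methoxy]methyl}-3-[(triethylsilyl)oxy]butanal
Conditions: iBu2AlH, THF, −78 °C; Rochelle salt work-up
Reagents that add atoms: none
Why: Weinreb amide reduction should stop at the aldehyde because the chelated tetrahedral aluminium adduct collapses only on work-up; the aldehyde is used at once to avoid α-epimerisation.

Step 6
Reactants: 8 (2R,3S)-2-{[(4-methoxyphenyl)methoxy]methyl}-3-[(triethylsilyl)oxy]butanal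
Product: 9 (3R,4R,5S,6S)-3-(methoxymethoxy)-5-{[(4-methoxyphenyl)methoxy]methyl}-6-[(triethylsilyl)oxy]hept-1-en-4-ol
Conditions: CH2=CHCH2OCH2OMe, s-BuLi, THF, −78 °C; (−)-Ipc2BOMe; BF3·OEt2; 8, −78 °C; NaOH, H2O2
Reagents that add atoms: 3-(methoxymethoxy)prop-1-ene C=CCOCOC
Why: Brown asymmetric γ-alkoxyallylboration, in which the (Z)-γ-(methoxymethoxy)allyl-Ipc2-borane adds through a closed chair to the si face of the aldehyde, should give the threo (3R,4R) mono-protected diol, with reagent control reinforced by the anti-Felkin preference of Z-γ-substituted allylboranes.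

Step 7
Reactants: 9 (3R,4R,5S,6S)-3-(methoxymethoxy)-5-{[(4-methoxyphenyl)methoxy]methyl}-6-[(triethylsilyl)oxy]hept-1-en-4-ol
Product: 10 (3R,4R,5S,6S)-3-(methoxymethoxy)-5-{[(4-methoxyphenyl)methoxy]methyl}-6-[(triethylsilyl)oxy]hept-1-en-4-yl 2-methylpropanoate
Conditions: iPrCOCl, pyridine, DMAP (cat.), CH2Cl2, 0 °C → rt
Reagents that add atoms: 2-methylpropanoyl chloride CC(C)C(=O)Cl
Why: DMAP-catalysed acylation of the only free hydroxyl installs the C2 isobutyrate of the target at the stage where this oxygen is uniquely unprotected.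

Step 8
Reactants: 10 (3R,4R,5S,6S)-3-(methoxymethoxy)-5-{[(4-methoxyphenyl)methoxy]methyl}-6-[(triethylsilyl)oxy]hept-1-en-4-yl 2-methylpropanoate
Product: 11 (3R,4R,5R,6S)-6-hydroxy-3-(methoxymethoxy)-5-{[(4-methoxyphenyl)methoxy]methyl}hept-1-en-4-yl 2-methylpropanoate
Conditions: PPTS, MeOH, 0 °C → rt
Reagents that add atoms: none
Why: Mild acid methanolysis should cleave the secondary triethylsilyl ether while the MOM ether, PMB ether and ester stay intact.

Step 9
Reactants: 11 (3R,4R,5R,6S)-6-hydroxy-3-(methoxymethoxy)-5-{[(4-methoxyphenyl)methoxy]methyl}hept-1-en-4-yl 2-methylpropanoate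
Product: 12 (3R,4R,5R,6S)-6-(acetyloxy)-3-(methoxymethoxy)-5-{[(4-methoxyphenyl)methoxy]methyl}hept-1-en-4-yl 2-methylpropanoate
Conditions: Ac2O, pyridine, DMAP (cat.), CH2Cl2, 0 °C → rt
Reagents that add atoms: acetic anhydride CC(=O)OC(C)=O
Why: Acetylation of the single free hydroxyl puts the side-chain acetate of the target in place.

Step 10
Reactants: 12 (3R,4R,5R,6S)-6-(acetyloxy)-3-(methoxymethoxy)-5-{[(4-methoxyphenyl)methoxy]methyl}hept-1-en-4-yl 2-methylpropanoate
Product: 13 (3R,4R,5R,6S)-6-(acetyloxy)-3-hydroxy-5-{[(4-methoxyphenyl)methoxy]methyl}hept-1-en-4-yl 2-methylpropanoate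
Conditions: TMSOTf, 2,2′-bipyridyl, CH2Cl2, 0 °C → rt; then H2O
Reagents that add atoms: none
Why: Silyl triflate/bipyridyl MOM cleavage proceeds through a pyridinium acetal that water hydrolyses under nearly neutral conditions, so the PMB ether and both esters should survive and acyl migration is not induced.

Step 11
Reactants: 13 (3R,4R,5R,6S)-6-(acetyloxy)-3-hydroxy-5-{[(4-methoxyphenyl)methoxy]methyl}hept-1-en-4-yl 2-methylpropanoate
Product: 15 (3R,4R,5R,6S)-6-(acetyloxy)-3-{[di(propan-2-yl)(prop-2-yn-1-yloxy)silyl]oxy}-5-{[(4-methoxyphenyl)methoxy]methyl}hept-1-en-4-yl 2-methylpropanoate, via chlorosilyl ether 14 (not isolated)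
Conditions: iPr2SiCl2, imidazole, CH2Cl2, 0 °C; then HC≡CCH2OH, rt
Reagents that add atoms: dichlorodi(propan-2-yl)silane CC(C)[Si](Cl)(Cl)C(C)C; prop-2-yn-1-ol C#CCO
Why: Sequential substitution at silicon (temporary silicon tether, mixed silaketal formation) links the allylic C3 oxygen to a propargyl unit and so prepares the seven-membered ring.

Step 12
Reactants: 15 (3R,4R,5R,6S)-6-(acetyloxy)-3-{[di(propan-2-yl)(prop-2-yn-1-yloxy)silyl]oxy}-5-{[(4-methoxyphenyl)methoxy]methyl}hept-1-en-4-yl 2-methylpropanoate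
Product: 16 (1R,2R,3S)-3-(acetyloxy)-1-[(7R)-5-ethenyl-2,2-di(propan-2-yl)-4,7-dihydro-1,3,2-dioxasilepin-7-yl]-2-{[(4-methoxyphenyl)methoxy]methyl}butyl 2-methylpropanoate
Conditions: second-generation Grubbs catalyst RuCl2(=CHPh)(H2IMes)(PCy3) (10 mol %), ethylene (1 atm), toluene, 60 °C
Reagents that add atoms: none
Why: Exo-mode ring-closing enyne metathesis of the silicon-tethered enyne should give the seven-membered dioxasilepine with a 1-vinyl-cycloalkene diene, the ring forcing the cis relation of C3 and the CH2O group on the new trisubstituted alkene.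

Step 13
Reactants: 16 (1R,2R,3S)-3-(acetyloxy)-1-[(7R)-5-ethenyl-2,2-di(propan-2-yl)-4,7-dihydro-1,3,2-dioxasilepin-7-yl]-2-{[(4-methoxyphenyl)methoxy]methyl}butyl 2-methylpropanoate
Product: 17 (1R,2R,3S)-3-(acetyloxy)-1-[(7R)-5-ethenyl-2,2-di(propan-2-yl)-4,7-dihydro-1,3,2-dioxasilepin-7-yl]-2-(hydroxymethyl)butyl 2-methylpropanoate
Conditions: DDQ, CH2Cl2/pH 7 buffer, 0 °C
Reagents that add atoms: none
Why: Oxidative PMB cleavage under buffered conditions is fast at 0 °C and should outrun any reaction of DDQ with the diene, leaving the silaketal and esters untouched.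

Step 14
Reactants: 17 (1R,2R,3S)-3-(acetyloxy)-1-[(7R)-5-ethenyl-2,2-di(propan-2-yl)-4,7-dihydro-1,3,2-dioxasilepin-7-yl]-2-(hydroxymethyl)butyl 2-methylpropanoate
Product: 19 (1R,2R,3E)-2-[(1S)-1-(acetyloxy)ethyl]-1-[(7R)-5-ethenyl-2,2-di(propan-2-yl)-4,7-dihydro-1,3,2-dioxasilepin-7-yl]-5-oxohex-3-en-1-yl 2-methylpropanoate, via aldehyde 18 (not isolated)
Conditions: Dess–Martin periodinane, NaHCO3, CH2Cl2, 0 °C; then Ph3P=CHC(O)CH3, rt
Reagents that add atoms: 1-(triphenyl-λ5-phosphanylidene)propan-2-one CC(=O)C=P(c1ccccc1)(c1ccccc1)c1ccccc1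
Why: Dess–Martin oxidation followed in the same flask by Wittig olefination with the stabilised, non-basic ylide should give the (E)-enone without β-elimination or epimerisation of the sensitive aldehyde.

Step 15
Reactants: 19 (1R,2R,3E)-2-[(1S)-1-(acetyloxy)ethyl]-1-[(7R)-5-ethenyl-2,2-di(propan-2-yl)-4,7-dihydro-1,3,2-dioxasilepin-7-yl]-5-oxohex-3-en-1-yl 2-methylpropanoate
Product: 20 cycloadduct: trans-fused hexahydroindene with C4=C5 double bond; 1β-[(1S)-1-(acetyloxy)ethyl]; 2α-(2-methylpropanoyloxy); 7β-acetyl; O-3β and the C4–CH2–O oxygen joined by Si(iPr)2; H-3a α; H-7a β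
Conditions: toluene (5 mM), BHT (cat.), 100 °C, sealed tube
Reagents that add atoms: none
Why: Thermal, concerted but asynchronous [4+2] cycloaddition (type 1 intramolecular Diels–Alder reaction of a terminally activated 1,3,8-nonatriene, the closest known reaction type), in which the acetyl-activated (E)-alkene adds suprafacially across the s-cis diene and the CH2O substituent on C4 makes C3a the nucleophilic terminus that bonds to the enone β-carbon C7a. The cyclopentane closes in the fused mode through the C3a–C7a bond over the three-atom tether C3–C2–C1, and the cyclohexene closes as the [4+2] ring through the C6–C7 bond. C3a is controlled by the dioxasilepine ring: it holds O-3 on the C4 side of the diene, so the tether leaves C3 on the opposite face and the dienophile can reach only that face, which places O-3 cis to C4 and trans to H-3a. C7a follows from the endo orientation of the acetyl group (tether exo), which gives the trans ring fusion, and C7 from the E geometry of the enone, which is transferred stereospecifically so that H-7 is trans to H-7a. The selectivity needed is endo over exo; it is secured by secondary overlap of the acetyl group and because only the endo mode keeps the C1 and C2 substituents pseudo-equatorial, whereas the exo mode would force the acetoxyethyl branch to eclipse the dienophile. Regiochemistry is fixed by the tether.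

Step 16
Reactants: 20 cycloadduct (silylene-bridged 7β-acetyl hexahydroindene)
Product: 21 diol: as 20 but with free 3β-hydroxyl and 4-(hydroxymethyl) groups
Conditions: HF·pyridine, pyridine, THF, 0 °C
Reagents that add atoms: none
Why: Fluoride cleavage of both Si–O bonds under buffered conditions removes the temporary ring while ketone and esters remain and acyl migration to O-3 is suppressed.

Step 17
Reactants: 21 diol (3β-hydroxy; 4-hydroxymethyl)
Product: 22 selenide: as 21 but with 4-[(phenylselanyl)methyl]; 3β-hydroxyl free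
Conditions: N-(phenylselanyl)phthalimide, Bu3P, THF, 0 °C → rt
Reagents that add atoms: N-(phenylselanyl)phthalimide O=C1N([Se]c2ccccc2)C(=O)c2ccccc12
Why: Grieco-type selenenylation through an alkoxyphosphonium ion is an SN2 process that should be selective for the primary allylic alcohol over the hindered secondary cyclopentanol.

Step 18
Reactants: 22 selenide (3β-hydroxyl free); 23 (2R)-2-methylbutanoic acid
Product: 24 ester: as 22 but with 3β-[(2R)-2-methylbutanoyl]oxy
Conditions: DCC, DMAP (cat.), CH2Cl2, 0 °C → rt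
Reagents that add atoms: none
Why: Steglich esterification acylates the only free hydroxyl under conditions mild enough to keep the α-stereocentre of the acid.

Step 19
Reactants: 24 ester (7β-acetyl; 4-[(phenylselanyl)methyl])
Product: 25 oxirane: as 24 but with 7β-[(2R)-2-methyloxiran-2-yl] in place of acetyl
Conditions: Me3S+ I−, KN(SiMe3)2, THF, −10 °C; then 24, −10 → 0 °C
Reagents that add atoms: trimethylsulfonium iodide C[S+](C)C.[I-]
Why: Corey–Chaykovsky epoxidation, in which the sulfonium ylide adds irreversibly to the methyl ketone anti to the C7–C7a bond and over the C6 methylene (Felkin–Anh, as in additions to ring-bound acetyl groups flanked by a branched carbon and a CH2), should give the (2R)-oxirane, the esters being far less electrophilic than the ketone at this temperature.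

Step 20
Reactants: 25 oxirane (4-[(phenylselanyl)methyl]; C4=C5)
Product: 28 (1R,2R,3R,3aS,5S,7S,7aR)-1-[(1S)-1-(acetyloxy)ethyl]-5-hydroxy-4-methylidene-7-[(2R)-2-methyloxiran-2-yl]-2-[(2-methylpropanoyl)oxy]octahydro-1H-inden-3-yl (2R)-2-methylbutanoate, via selenoxide 26 (not isolated), via selenenate ester 27 (not isolated)
Conditions: 30% aq. H2O2, pyridine, CH2Cl2, 0 °C → rt
Reagents that add atoms: hydrogen peroxide OO
Why: Oxidation to the allylic selenoxide triggers a suprafacial [2,3]-sigmatropic shift that moves oxygen to C5 and the double bond to the exocyclic position, and delivery to the α face of C5 (axial, chair-forming, opposed only by the axial hydrogens at C3a and C7) should give the 5α-alcohol.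

Step 21
Reactants: 29 butane-2,3-dione; 30 tert-butyl (triphenyl-λ5-phosphanylidene)acetate
Product: 31 tert-butyl (2E)-3-methyl-4-oxopent-2-enoate
Conditions: CH2Cl2, rt (29 in excess)
Reagents that add atoms: none
Why: Wittig mono-olefination of the 1,2-diketone with a stabilised ylide should give the E enoate (ester trans to acetyl).

Step 22
Reactants: 31 tert-butyl (2E)-3-methyl-4-oxopent-2-enoate
Product: 32 tert-butyl (2E,4S)-4-hydroxy-3-methylpent-2-enoate
Conditions: (R)-2-methyl-CBS-oxazaborolidine (10 mol %), BH3·SMe2, THF, −20 °C; MeOH quench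
Reagents that add atoms: none
Why: CBS reduction of the alkenyl methyl ketone, with the alkenyl group as the large substituent, should give the (S)-allylic alcohol with the (R)-catalyst by 1,2-hydride delivery.

Step 23
Reactants: 32 tert-butyl (2E,4S)-4-hydroxy-3-methylpent-2-enoate
Product: 33 tert-butyl (2E,4S)-4-(acetyloxy)-3-methylpent-2-enoate
Conditions: Ac2O, pyridine, DMAP (cat.), CH2Cl2, 0 °C → rt
Reagents that add atoms: acetic anhydride CC(=O)OC(C)=O
Why: Standard acetylation of the secondary allylic alcohol with retention.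

Step 24
Reactants: 33 tert-butyl (2E,4S)-4-(acetyloxy)-3-methylpent-2-enoate
Product: 34 (2E,4S)-4-(acetyloxy)-3-methylpent-2-enoic acid
Conditions: TFA, CH2Cl2, 0 °C → rt
Reagents that add atoms: none
Why: Acidolysis of the tert-butyl ester leaves the acetate intact, because the electron-poor alkene disfavours ionisation of the allylic acetate.

Step 25
Reactants: 28 (1R,2R,3R,3aS,5S,7S,7aR)-1-[(1S)-1-(acetyloxy)ethyl]-5-hydroxy-4-methylidene-7-[(2R)-2-methyloxiran-2-yl]-2-[(2-methylpropanoyl)oxy]octahydro-1H-inden-3-yl (2R)-2-methylbutanoate; 34 (2E,4S)-4-(acetyloxy)-3-methylpent-2-enoic acid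
Product: 35 (1R,2R,3R,3aS,5S,7S,7aR)-1-[(1S)-1-(acetyloxy)ethyl]-4-methylidene-3-{[(2R)-2-methylbutanoyl]oxy}-7-[(2R)-2-methyloxiran-2-yl]-2-[(2-methylpropanoyl)oxy]octahydro-1H-inden-5-yl (2E,4S)-4-(acetyloxy)-3-methylpent-2-enoate (target)
Conditions: EDC, DMAP, CH2Cl2, 0 °C → rt
Reagents that add atoms: none
Why: Steglich-type esterification of the last free hydroxyl with retention at C5 completes the target; the acid has no α-stereocentre and the oxirane tolerates the neutral conditions.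

**Compound list**

1 | 3-[(4-methoxyphenyl)methoxy]propanoic acid | OC(=O)CCOCc1ccc(OC)cc1 | starting material
2 | (4R)-4-benzyl-1,3-oxazolidin-2-one | O=C1N[C@H](Cc2ccccc2)CO1 | starting material
3 | 2,2-dimethylpropanoic 3-[(4-methoxyphenyl)methoxy]propanoic anhydride | CC(C)(C)C(=O)OC(=O)CCOCc1ccc(OC)cc1 | intermediate
4 | (4R)-4-benzyl-3-{3-[(4-methoxyphenyl)methoxy]propanoyl}-1,3-oxazolidin-2-one | O=C(CCOCc1ccc(OC)cc1)N1[C@H](Cc2ccccc2)COC1=O | intermediate
5 | (4R)-4-benzyl-3-[(2R,3S)-3-hydroxy-2-{[(4-methoxyphenyl)methoxy]methyl}butanoyl]-1,3-oxazolidin-2-one | O=C([C@@H]([C@H](C)O)COCc1ccc(OC)cc1)N1[C@H](Cc2ccccc2)COC1=O | intermediate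
6 | (2R,3S)-3-hydroxy-N-methoxy-2-{[(4-methoxyphenyl)methoxy]methyl}-N-methylbutanamide | CON(C)C(=O)[C@@H]([C@H](C)O)COCc1ccc(OC)cc1 | intermediate
7 | (2R,3S)-N-methoxy-2-{[(4-methoxyphenyl)methoxy]methyl}-N-methyl-3-[(triethylsilyl)oxy]butanamide | CON(C)C(=O)[C@@H]([C@H](C)O[Si](CC)(CC)CC)COCc1ccc(OC)cc1 | intermediate
8 | (2R,3S)-2-{[(4-methoxyphenyl)methoxy]methyl}-3-[(triethylsilyl)oxy]butanal | O=C[C@@H]([C@H](C)O[Si](CC)(CC)CC)COCc1ccc(OC)cc1 | intermediate
9 | (3R,4R,5S,6S)-3-(methoxymethoxy)-5-{[(4-methoxyphenyl)methoxy]methyl}-6-[(triethylsilyl)oxy]hept-1-en-4-ol | C=C[C@@H](OCOC)[C@H](O)[C@@H]([C@H](C)O[Si](CC)(CC)CC)COCc1ccc(OC)cc1 | intermediate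
10 | (3R,4R,5S,6S)-3-(methoxymethoxy)-5-{[(4-methoxyphenyl)methoxy]methyl}-6-[(triethylsilyl)oxy]hept-1-en-4-yl 2-methylpropanoate | C=C[C@@H](OCOC)[C@H](OC(=O)C(C)C)[C@@H]([C@H](C)O[Si](CC)(CC)CC)COCc1ccc(OC)cc1 | intermediate
11 | (3R,4R,5R,6S)-6-hydroxy-3-(methoxymethoxy)-5-{[(4-methoxyphenyl)methoxy]methyl}hept-1-en-4-yl 2-methylpropanoate | C=C[C@@H](OCOC)[C@H](OC(=O)C(C)C)[C@@H]([C@H](C)O)COCc1ccc(OC)cc1 | intermediate
12 | (3R,4R,5R,6S)-6-(acetyloxy)-3-(methoxymethoxy)-5-{[(4-methoxyphenyl)methoxy]methyl}hept-1-en-4-yl 2-methylpropanoate | C=C[C@@H](OCOC)[C@H](OC(=O)C(C)C)[C@@H]([C@H](C)OC(C)=O)COCc1ccc(OC)cc1 | intermediate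
13 | (3R,4R,5R,6S)-6-(acetyloxy)-3-hydroxy-5-{[(4-methoxyphenyl)methoxy]methyl}hept-1-en-4-yl 2-methylpropanoate | C=C[C@@H](O)[C@H](OC(=O)C(C)C)[C@@H]([C@H](C)OC(C)=O)COCc1ccc(OC)cc1 | intermediate
14 | (3R,4R,5R,6S)-6-(acetyloxy)-3-{[chlorodi(propan-2-yl)silyl]oxy}-5-{[(4-methoxyphenyl)methoxy]methyl}hept-1-en-4-yl 2-methylpropanoate | C=C[C@@H](O[Si](Cl)(C(C)C)C(C)C)[C@H](OC(=O)C(C)C)[C@@H]([C@H](C)OC(C)=O)COCc1ccc(OC)cc1 | intermediate
15 | (3R,4R,5R,6S)-6-(acetyloxy)-3-{[di(propan-2-yl)(prop-2-yn-1-yloxy)silyl]oxy}-5-{[(4-methoxyphenyl)methoxy]methyl}hept-1-en-4-yl 2-methylpropanoate | C=C[C@@H](O[Si](OCC#C)(C(C)C)C(C)C)[C@H](OC(=O)C(C)C)[C@@H]([C@H](C)OC(C)=O)COCc1ccc(OC)cc1 | intermediate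
16 | (1R,2R,3S)-3-(acetyloxy)-1-[(7R)-5-ethenyl-2,2-di(propan-2-yl)-4,7-dihydro-1,3,2-dioxasilepin-7-yl]-2-{[(4-methoxyphenyl)methoxy]methyl}butyl 2-methylpropanoate | C=CC1=C[C@@H](O[Si](C(C)C)(C(C)C)OC1)[C@H](OC(=O)C(C)C)[C@@H]([C@H](C)OC(C)=O)COCc1ccc(OC)cc1 | intermediate
17 | (1R,2R,3S)-3-(acetyloxy)-1-[(7R)-5-ethenyl-2,2-di(propan-2-yl)-4,7-dihydro-1,3,2-dioxasilepin-7-yl]-2-(hydroxymethyl)butyl 2-methylpropanoate | C=CC1=C[C@@H](O[Si](C(C)C)(C(C)C)OC1)[C@H](OC(=O)C(C)C)[C@@H]([C@H](C)OC(C)=O)CO | intermediate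
18 | (1R,2R,3S)-3-(acetyloxy)-1-[(7R)-5-ethenyl-2,2-di(propan-2-yl)-4,7-dihydro-1,3,2-dioxasilepin-7-yl]-2-formylbutyl 2-methylpropanoate | C=CC1=C[C@@H](O[Si](C(C)C)(C(C)C)OC1)[C@H](OC(=O)C(C)C)[C@@H]([C@H](C)OC(C)=O)C=O | intermediate
19 | (1R,2R,3E)-2-[(1S)-1-(acetyloxy)ethyl]-1-[(7R)-5-ethenyl-2,2-di(propan-2-yl)-4,7-dihydro-1,3,2-dioxasilepin-7-yl]-5-oxohex-3-en-1-yl 2-methylpropanoate | C=CC1=C[C@@H](O[Si](C(C)C)(C(C)C)OC1)[C@H](OC(=O)C(C)C)[C@@H]([C@H](C)OC(C)=O)/C=C/C(C)=O | intermediate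
20 | cycloadduct: trans-fused hexahydroindene (C4=C5); 1β-[(1S)-1-(acetyloxy)ethyl]; 2α-(2-methylpropanoyloxy); 7β-acetyl; O-3β and C4–CH2–O bridged by Si(iPr)2; H-3a α; H-7a β | C3C=1[C@H]2[C@@H](O[Si](C(C)C)(C(C)C)O3)[C@H](OC(=O)C(C)C)[C@@H]([C@H](C)OC(C)=O)[C@@H]2[C@@H](C(C)=O)CC=1 | intermediate
21 | diol: as 20 with 3β-hydroxyl and 4-(hydroxymethyl) in place of the silylene bridge | OCC=1[C@H]2[C@@H](O)[C@H](OC(=O)C(C)C)[C@@H]([C@H](C)OC(C)=O)[C@@H]2[C@@H](C(C)=O)CC=1 | intermediate
22 | selenide: as 21 with 4-[(phenylselanyl)methyl] | c1ccccc1[Se]CC=1[C@H]2[C@@H](O)[C@H](OC(=O)C(C)C)[C@@H]([C@H](C)OC(C)=O)[C@@H]2[C@@H](C(C)=O)CC=1 | intermediate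
23 | (2R)-2-methylbutanoic acid | CC[C@@H](C)C(=O)O | starting material
24 | ester: as 22 with 3β-[(2R)-2-methylbutanoyl]oxy | c1ccccc1[Se]CC=1[C@H]2[C@@H](OC(=O)[C@H](C)CC)[C@H](OC(=O)C(C)C)[C@@H]([C@H](C)OC(C)=O)[C@@H]2[C@@H](C(C)=O)CC=1 | intermediate
25 | oxirane: as 24 with 7β-[(2R)-2-methyloxiran-2-yl] in place of acetyl | c1ccccc1[Se]CC=1[C@H]2[C@@H](OC(=O)[C@H](C)CC)[C@H](OC(=O)C(C)C)[C@@H]([C@H](C)OC(C)=O)[C@@H]2[C@@H]([C@]3(C)CO3)CC=1 | intermediate
26 | selenoxide of 25 (configuration at Se not defined) | O=[Se](c1ccccc1)CC=1[C@H]2[C@@H](OC(=O)[C@H](C)CC)[C@H](OC(=O)C(C)C)[C@@H]([C@H](C)OC(C)=O)[C@@H]2[C@@H]([C@]3(C)CO3)CC=1 | intermediate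
27 | 5α-O-(phenylselanyl) selenenate ester of 28 | C=C1[C@H]2[C@@H](OC(=O)[C@H](C)CC)[C@H](OC(=O)C(C)C)[C@@H]([C@H](C)OC(C)=O)[C@@H]2[C@@H]([C@]2(C)CO2)C[C@@H]1O[Se]c1ccccc1 | intermediate
28 | (1R,2R,3R,3aS,5S,7S,7aR)-1-[(1S)-1-(acetyloxy)ethyl]-5-hydroxy-4-methylidene-7-[(2R)-2-methyloxiran-2-yl]-2-[(2-methylpropanoyl)oxy]octahydro-1H-inden-3-yl (2R)-2-methylbutanoate | C=C1[C@H]2[C@@H](OC(=O)[C@H](C)CC)[C@H](OC(=O)C(C)C)[C@@H]([C@H](C)OC(C)=O)[C@@H]2[C@@H]([C@]2(C)CO2)C[C@@H]1O | intermediate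
29 | butane-2,3-dione | CC(=O)C(C)=O | starting material
30 | tert-butyl (triphenyl-λ5-phosphanylidene)acetate | CC(C)(C)OC(=O)C=P(c1ccccc1)(c1ccccc1)c1ccccc1 | starting material
31 | tert-butyl (2E)-3-methyl-4-oxopent-2-enoate | CC(=O)/C(C)=C/C(=O)OC(C)(C)C | intermediate
32 | tert-butyl (2E,4S)-4-hydroxy-3-methylpent-2-enoate | C[C@H](O)/C(C)=C/C(=O)OC(C)(C)C | intermediate
33 | tert-butyl (2E,4S)-4-(acetyloxy)-3-methylpent-2-enoate | C[C@H](OC(C)=O)/C(C)=C/C(=O)OC(C)(C)C | intermediate
34 | (2E,4S)-4-(acetyloxy)-3-methylpent-2-enoic acid | C[C@H](OC(C)=O)/C(C)=C/C(=O)O | intermediate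
35 | (1R,2R,3R,3aS,5S,7S,7aR)-1-[(1S)-1-(acetyloxy)ethyl]-4-methylidene-3-{[(2R)-2-methylbutanoyl]oxy}-7-[(2R)-2-methyloxiran-2-yl]-2-[(2-methylpropanoyl)oxy]octahydro-1H-inden-5-yl (2E,4S)-4-(acetyloxy)-3-methylpent-2-enoate | C=C1[C@H]2[C@@H](OC(=O)[C@H](C)CC)[C@H](OC(=O)C(C)C)[C@@H]([C@H](C)OC(C)=O)[C@@H]2[C@@H]([C@]2(C)CO2)C[C@@H]1OC(=O)/C=C(\C)[C@H](C)OC(C)=O | target

**Step count and risks**

Total step count: 25. Longest linear sequence: 21 steps (steps 1–20 and 25); steps 21–24 form the side-chain branch.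

Steps most likely to fail:

1. Step 19 (ylide addition to the C7 acetyl group). The risk is low or reversed facial selectivity at the new quaternary oxirane carbon, which is controlled only by the neighbouring ring stereocentre. The fallback exchanges the roles of the two carbon substituents, so that the same facial preference delivers the opposite configuration. It sets out from aldehyde 18, which is olefinated with 1-chloro-3-(triphenyl-λ5-phosphanylidene)propan-2-one to the chloromethyl enone F1 and cyclised as in step 15 to the chloroacetyl cycloadduct F2. MeTi(OiPr)3, which is chemoselective for ketones over esters, then adds methyl to give the chlorohydrin F3. The chlorohydrin is carried as a masked oxirane through the operations of steps 16–18: HF·pyridine to the diol F4, selenenylation to the selenide F5 and Steglich esterification with 23 to the ester F6. DBU in CH2Cl2 then closes the oxirane by displacement of chloride with retention at the quaternary carbon, and the route is rejoined at 25.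

2. Step 20 (selenoxide [2,3] shift). The risk is delivery of oxygen to the β face of C5, which would give the equatorial C5 epimer together with or instead of 28. The fallback sets out from the C5 alcohol obtained in step 20 (28 and its epimer). It is oxidised with Dess–Martin periodinane to the 4-methylidene-5-ketone F7, and a reagent-controlled 1,2-reduction with (R)-2-methyl-CBS-oxazaborolidine and catecholborane at −78 °C (the methylidene-bearing carbon acting as the large group) returns the route to 28.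

3. Step 15 (cycloaddition). The risk is erosion of the endo (trans-fused) preference at 100 °C, or loss of the triene by polymerisation before it cyclises. The fallback changes the activation mode and sets out from aldehyde 18. Wittig olefination with (triphenyl-λ5-phosphanylidene)acetaldehyde gives the enal F8. Iminium-ion catalysis with dibenzylammonium trifluoroacetate in MeCN/H2O at room temperature (or a matched chiral imidazolidinone salt) lowers the dienophile LUMO and should give the 7β-formyl cycloadduct F9 with a stronger endo preference. MeTi(OiPr)3 adds to the aldehyde to give the carbinol F10 (configuration at the carbinol carbon irrelevant), and Dess–Martin oxidation returns the route to 20.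

Further compounds

F1 | step 19 | (1R,2R,3E)-2-[(1S)-1-(acetyloxy)ethyl]-6-chloro-1-[(7R)-5-ethenyl-2,2-di(propan-2-yl)-4,7-dihydro-1,3,2-dioxasilepin-7-yl]-5-oxohex-3-en-1-yl 2-methylpropanoate | C=CC1=C[C@@H](O[Si](C(C)C)(C(C)C)OC1)[C@H](OC(=O)C(C)C)[C@@H]([C@H](C)OC(C)=O)/C=C/C(=O)CCl
F2 | step 19 | chloroacetyl cycloadduct: as 20 with 7β-(chloroacetyl) | C3C=1[C@H]2[C@@H](O[Si](C(C)C)(C(C)C)O3)[C@H](OC(=O)C(C)C)[C@@H]([C@H](C)OC(C)=O)[C@@H]2[C@@H](C(=O)CCl)CC=1
F3 | step 19 | chlorohydrin: as 20 with 7β-[(2R)-1-chloro-2-hydroxypropan-2-yl] | C3C=1[C@H]2[C@@H](O[Si](C(C)C)(C(C)C)O3)[C@H](OC(=O)C(C)C)[C@@H]([C@H](C)OC(C)=O)[C@@H]2[C@@H]([C@](O)(C)CCl)CC=1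
F4 | step 19 | chlorohydrin diol: as 21 with 7β-[(2R)-1-chloro-2-hydroxypropan-2-yl] | OCC=1[C@H]2[C@@H](O)[C@H](OC(=O)C(C)C)[C@@H]([C@H](C)OC(C)=O)[C@@H]2[C@@H]([C@](O)(C)CCl)CC=1
F5 | step 19 | chlorohydrin selenide: as 22 with 7β-[(2R)-1-chloro-2-hydroxypropan-2-yl] | c1ccccc1[Se]CC=1[C@H]2[C@@H](O)[C@H](OC(=O)C(C)C)[C@@H]([C@H](C)OC(C)=O)[C@@H]2[C@@H]([C@](O)(C)CCl)CC=1
F6 | step 19 | chlorohydrin ester: as 24 with 7β-[(2R)-1-chloro-2-hydroxypropan-2-yl] | c1ccccc1[Se]CC=1[C@H]2[C@@H](OC(=O)[C@H](C)CC)[C@H](OC(=O)C(C)C)[C@@H]([C@H](C)OC(C)=O)[C@@H]2[C@@H]([C@](O)(C)CCl)CC=1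
F7 | step 20 | 4-methylidene-5-ketone: as 28 with C5=O in place of C5–OH | C=C1[C@H]2[C@@H](OC(=O)[C@H](C)CC)[C@H](OC(=O)C(C)C)[C@@H]([C@H](C)OC(C)=O)[C@@H]2[C@@H]([C@]2(C)CO2)CC1=O
F8 | step 15 | (1R,2R,3E)-2-[(1S)-1-(acetyloxy)ethyl]-1-[(7R)-5-ethenyl-2,2-di(propan-2-yl)-4,7-dihydro-1,3,2-dioxasilepin-7-yl]-5-oxopent-3-en-1-yl 2-methylpropanoate | C=CC1=C[C@@H](O[Si](C(C)C)(C(C)C)OC1)[C@H](OC(=O)C(C)C)[C@@H]([C@H](C)OC(C)=O)/C=C/C=O
F9 | step 15 | formyl cycloadduct: as 20 with 7β-formyl | C3C=1[C@H]2[C@@H](O[Si](C(C)C)(C(C)C)O3)[C@H](OC(=O)C(C)C)[C@@H]([C@H](C)OC(C)=O)[C@@H]2[C@@H](C=O)CC=1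
F10 | step 15 | carbinol: as 20 with 7β-(1-hydroxyethyl), carbinol configuration not defined | C3C=1[C@H]2[C@@H](O[Si](C(C)C)(C(C)C)O3)[C@H](OC(=O)C(C)C)[C@@H]([C@H](C)OC(C)=O)[C@@H]2[C@@H](C(C)O)CC=1
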